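## Structural features

The target consists of three hexasubstituted benzene rings joined in a row by two methylene bridges, and it has no stereocentre. Ring B is a 2,4,6-trihydroxyacetophenone unit (acetyl on B1, hydroxyls on B2, B4 and B6) that carries the bridges on B3 and B5. Each outer ring is a butyrophenone in which, counting from the butyryl carbon C1, C3 bears methyl, C5 the bridge, C6 a hydroxyl, and C2 and C4 bear oxygen. In ring A the methyl ether is on O4 and O2 is free, whereas in ring C the methyl ether is on O2 and O4 is free, so the outer rings are constitutional isomers and a reading with two identical outer rings would be wrong. The fragile elements are the diarylmethane bridges between phloroglucinol-type rings (redistributed through quinone methides in hot acid or base), the air-sensitive polyphenol array, and the O2 methyl ether of ring C, which lies ortho to the ketone and is the first ether lost to chelating Lewis acids. The real difficulty is twofold: each outer ring needs the ketone between O2 and O6 with O2 and O4 differentiated in opposite senses, and the rings must be joined in the order A–B–C on a central ring whose two nucleophilic carbons are equivalent. The key step exploits that in both outer rings C1 (butyryl) and C6 (hydroxyl) are neighbours, with oxygen-bearing C2 on one side and C5, unsubstituted until the bridge is made, on the other, so that an aryne across C1–C6 can take up butanoic acid with its oxygen on C6 and its acyl group on C1.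

## Logic of the disconnections

28 is cut at the B5–CH2 bond. This removes ring C as 14, with the bridge carbon traced to a one-carbon iminium reagent (via 26 and 27), and leaves 25. The cut is made last because the more easily ionised quinone methide precursor then meets the sensitive dimer under the mildest conditions. The forward step must alkylate B5 through carbon without redistributing the existing bridge.

25 is cut at the B3–CH2 bond into 21 and 22 (via 23 and 24). This reduces the unsymmetrical trimer to three simple arenes. The forward step must stop at monoalkylation of 22, whose two free carbons are equivalent.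

14 is traced back to 13 and 21 to 20 by restoring a benzylic O–C bond (on O4 of 14, on O2 of 21). One neutral deprotection then serves both rings, and no Lewis acid touches the O2 methyl ether of ring C. The forward step must cleave a benzylic ether without reducing the aryl ketone.

13 is cut at C1–C(=O) and C6–O into 9 and 10 (via 11 and 12), and 20 in the same way into 17 and 10 (via 18 and 19). Two adjacent substituents are removed at once and the hexasubstituted ketone becomes a pentasubstituted arene. The forward step must put oxygen on C6 and the acyl group on C1, and acyl transfer must beat protonation of the aryl anion.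

9 is cut at C–Si and O–S back to 5 (via 7 and 8), and 17 back to 6 (via 15 and 16). The silyl group comes from oxygen by an O→C shift, so no separate silylation of carbon is needed. The forward step must run halogen–lithium exchange faster than any reaction at the benzylic ether.

5 and 6 are both cut at C–Br back to 4. Its two ortho positions differ only in the neighbouring ether, so one bromination supplies the precursors of both rings. The forward step must monobrominate, and the isomers must be separated.

4 is cut at its phenolic C–O bond (as C–B, via 3) to 2, and 2 at O–CH2Ar to 1. The oxygen sits meta to both ethers, which electrophilic substitution cannot deliver. The forward step needs a sterically controlled C–H functionalisation that ignores the ring of the protecting group.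

## Other disconnections considered

Alternative 1: The cut is at C2–C3 and C4–C5 of each outer ring: C3 and C4 come from an ynol ether, and C5, C6, C1 and C2 from a cyclobutenone already on the bridge. In the forward step the bis(3-ethoxycyclobutenone) A1 is heated with the ynol ether 1-methoxyprop-1-yne A2 in an inert solvent. Each cyclobutenone ring of A1 would open to a vinylketene, add A2 in a [2+2] sense, reopen and close by 6π electrocyclisation to give the bis-phenol A3 (twofold Danheiser benzannulation).
- In favour: both bridges exist before any phloroglucinol ring is formed, so no quinone methide coupling or bridge scrambling arises. On this point it is better than the chosen plan. The ring pattern is fixed by the polarity of A2, which equals the regiocontrol of the aryne insertion. Conditions are neutral.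
- Against: A3 carries two identical outer rings, both with the ring A pattern (free hydroxyl on C2, methoxy on C4). Ring C would need a methyl ether on the new C2 hydroxyl and a removable ether on O4, that is, a second alkyne and a methylation on one arm only. A twofold annulation cannot do this, so the step leads to the symmetrical isomer.
- Remaining work even for ring A: butyrylation at C1, removal of the O6 ethyl ether beside the O4 methyl ether, acetylation of ring B in competition with the outer rings, and removal of three benzyl ethers. A1 also needs a multistep synthesis.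
- Comparison: structurally it secures the bridges but cannot tell the outer rings apart. Mechanistically a pericyclic cascade stands against an anionic aryne addition, both regiodefined. In step economy the chosen plan is shorter.

Alternative 2: The cut is at B3–CH2, B5–CH2 and the B4–O bond (as C–B). In the forward step iodide A4 reacts with two equivalents of benzylic chloride A5 in the presence of Pd(OAc)2 and norbornene A6 , and bis(pinacolato)diboron A7 terminates the sequence to give boronate A8 (Catellani reaction). Zerovalent palladium inserts into the C–I bond of A4 and A6 relays the metal to each ortho C–H through a divalent palladacycle. A5 adds oxidatively to give tetravalent palladium, and reductive elimination forms each bridge. After extrusion of A6 the arylpalladium species is borylated at the ipso carbon by A7 and the cycle closes.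
- In favour: three rings are joined and the B4 oxygen is prepared in one operation, the bridge positions are unambiguous, and no quinone methide equilibrium is involved. In convergence and in freedom from scrambling it is the better of the two plans.
- Against: both ortho positions receive the same electrophile, so A8 again has two ring A units. The target would need two different benzylic chlorides, which the relay cannot place selectively. A5 is hexasubstituted and electron-rich (slow oxidative addition, easy ionisation), the ortho C–H bonds of A4 are flanked by benzyloxy groups, and the ketones are enolisable under the basic conditions.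
- Comparison: structurally it is equal to the chosen plan in placing the bridges and worse in differentiating the outer rings. Mechanistically the relay asks for two hindered alkylations in sequence, against two simple conjugate additions. In step economy it is longer, because the outer-ring monomers still have to be made first and protection, chloromethylation, C–B oxidation and six debenzylations are added.

Alternative 3: The cut is at C5–C6 and C1–C2 of each outer ring. In the forward step butyrylketene A10 , released by thermolysis of the acyl Meldrum's acid A9 , is attacked at its central carbon by each diene terminus of the bis(silyloxydiene) A11 . The resulting diketone carbon then acylates the ketene acetal carbon (Claisen-type closure), which would give the bis(acylphloroglucinol) A12 .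
- In favour: each outer ring is born with its butyryl group and its O4 methyl ether, so ring A needs no later adjustment. On this point it is better than the chosen plan, which needs a deprotection.
- Against: the C2 oxygen arises from the ester carbon as a free hydroxyl, so ring C (methyl on O2, O4 free) could only be reached by methylating one of two chelated hydroxyls selectively. A12 again shows the symmetrical pattern.
- Mechanistic risks: A10 can react as a heterodiene or acylate on oxygen, the diene terminus of A11 is substituted and hindered, and the thermolysis of A9 threatens the silyl ketene acetal units of A11. Ring B must then be acetylated between two benzyloxy groups, and A11 needs a long synthesis.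
- Comparison: structurally it is equal or better for ring A and worse for ring C. Mechanistically it is less predictable than the aryne insertion. In step economy it is longer overall.

Key step: step 5

Remarks on the chemistry (before the steps):
- Assumption: the outer rings are taken as the constitutional isomers that the connectivity of the target shows. One monomer joined twice to ring B would give the symmetrical isomer, so two monomers (21 for ring A, 14 for ring C) are made and attached one after the other.
- Precursor design. A silyl triflate with two methyl ethers can only lead to the ring A pattern, because the ether ortho to the ketone is the one that chelating Lewis acids remove. The precursors here carry one methyl and one 4-methoxybenzyl ether. Silicon next to methoxy (9) gives ring C; silicon next to the benzylic ether (17) gives ring A. Both are unmasked by hydrogenolysis, so no BCl3 is needed.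
- 4-Methoxybenzyl is preferred to benzyl because every aromatic C–H of its ring has an ortho substituent and is shielded in the borylation of step 2.
- Outer-ring locants C1–C6 are those of the target rings and are used for all intermediates.
- The aryne insertion is run twice. Step 5 carries the strategy; step 8 is the same reaction on the regioisomeric precursor.
- KHSO5 is used as its commercial triple salt 2KHSO5·KHSO4·K2SO4. dtbpy is 4,4'-di-tert-butyl-2,2'-bipyridine.

## Steps

Step 1
Reactants: 1 3-methoxy-2-methylphenol
Product: 2 1-methoxy-3-[(4-methoxyphenyl)methoxy]-2-methylbenzene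
Conditions: 4-methoxybenzyl chloride (1.1 equiv), K2CO3, DMF, 60 °C
Reagents that add atoms: 4-methoxybenzyl chloride, COc1ccc(CCl)cc1
Why: Williamson etherification of the phenoxide of 1 with a benzylic chloride; the 4-methoxybenzyl ether withstands organolithium reagents, triflation and fluoride and is later removed by hydrogenolysis, which leaves aryl methyl ethers alone.

Step 2
Reactants: 2 1-methoxy-3-[(4-methoxyphenyl)methoxy]-2-methylbenzene
Product: 4 3-methoxy-5-[(4-methoxyphenyl)methoxy]-4-methylphenol, via arylboronate 3 (not isolated)
Conditions: [Ir(OMe)(cod)]2 (1.5 mol %), dtbpy (3 mol %), B2pin2 (0.6 equiv), THF, 80 °C; then KHSO5, acetone/H2O, 0 °C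
Reagents that add atoms: potassium peroxymonosulfate, [K+].[O-]S(=O)(=O)OO; bis(pinacolato)diboron, CC1(C)OB(OC1(C)C)B1OC(C)(C)C(C)(C)O1 (boron of 3 only)
Why: Iridium-catalysed C–H borylation (active species a trivalent iridium tris(boryl) complex) is governed by steric access and should select C5 of 2, the only aromatic C–H without an ortho substituent, while every C–H of the 4-methoxybenzyl ring has an ortho neighbour and should react much more slowly. Oxidation of the C–B bond with KHSO5 keeps the position and gives the phenol meta to both ethers, a pattern electrophilic substitution cannot reach.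

Step 3
Reactants: 4 3-methoxy-5-[(4-methoxyphenyl)methoxy]-4-methylphenol
Product: 5 2-bromo-3-methoxy-5-[(4-methoxyphenyl)methoxy]-4-methylphenol and 6 2-bromo-5-methoxy-3-[(4-methoxyphenyl)methoxy]-4-methylphenol
Conditions: NBS (1.0 equiv), CH2Cl2, −78 → −40 °C; chromatographic separation
Reagents that add atoms: N-bromosuccinimide, O=C1CCC(=O)N1Br
Why: Electrophilic aromatic bromination of a phenol whose para position is blocked by methyl can only occur at the two ortho carbons, which differ solely in the neighbouring ether, so both monobromides are expected, 5 (bromine next to the smaller methoxy group) probably in the larger share. Both are wanted, 5 for ring C and 6 for ring A, and one equivalent of NBS at low temperature limits dibromination.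

Step 4
Reactants: 5 2-bromo-3-methoxy-5-[(4-methoxyphenyl)methoxy]-4-methylphenol
Product: 9 3-methoxy-5-[(4-methoxyphenyl)methoxy]-4-methyl-2-(trimethylsilyl)phenyl trifluoromethanesulfonate, via silyl ether 7 (not isolated), via lithium phenoxide 8 (not isolated)
Conditions: HMDS, THF, 65 °C, then evaporation; n-BuLi (1.1 equiv), THF, −100 °C; Tf2O (1.2 equiv), −100 → −78 °C
Reagents that add atoms: hexamethyldisilazane, C[Si](C)(C)N[Si](C)(C)C; trifluoromethanesulfonic anhydride, O=S(=O)(OS(=O)(=O)C(F)(F)F)C(F)(F)F; n-butyllithium, [Li]CCCC (lithium of 8 only)
Why: O-Silylation, bromine–lithium exchange and 1,3 O→C silyl migration (retro-Brook rearrangement) should place silicon on the former C–Br carbon and release lithium phenoxide 8, which is triflated in the same flask. At −100 °C the exchange is much faster than deprotonation of the benzylic ether CH2.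

Step 5
Reactants: 9 3-methoxy-5-[(4-methoxyphenyl)methoxy]-4-methyl-2-(trimethylsilyl)phenyl trifluoromethanesulfonate; 10 butanoic acid (1.2 equiv)
Product: 13 1-{6-hydroxy-2-methoxy-4-[(4-methoxyphenyl)methoxy]-3-methylphenyl}butan-1-one, via aryne 11 (not isolated), via aryl anion 12 (not isolated)
Conditions: CsF (4 equiv), THF, 125 °C, sealed pressure tube; then aq. NH4Cl
Reagents that add atoms: cesium fluoride, [Cs+].[F-] (cesium of 12 only)
Why: Fluoride attacks silicon in 9 and triflate leaves from the neighbouring carbon, giving aryne 11 under conditions the 4-methoxybenzyl ether tolerates. The O2 methoxy group next to C1 polarises and distorts the C1–C6 triple bond so that C6, whose neighbour C5 carries only hydrogen, is both the more electrophilic and the less hindered terminus, and the butanoate oxygen adds there. The aryl anion 12 is thus formed at C1, where the adjacent C–O bond stabilises it inductively. It attacks the ester carbonyl through a four-membered transition state and the acyl group moves from oxygen to carbon, an anionic Fries-type shift driven by formation of the cesium phenoxide of an ortho-hydroxyaryl ketone. The closest known reaction type is the fluoride-induced formal insertion of arynes into the acyl–oxygen bond of carboxylic acids. No ring is closed and no stereocentre is formed. Two selectivities are needed: oxygen must add at C6 and not at C1, which the methoxy group and the open C5 position secure (the remote O4 ether has only a weak opposing influence); and acyl transfer must outrun protonation of 12, which the high temperature, the excess of CsF holding the acid as its carboxylate and the use of only a slight excess of acid should favour.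

Step 6
Reactants: 13 1-{6-hydroxy-2-methoxy-4-[(4-methoxyphenyl)methoxy]-3-methylphenyl}butan-1-one
Product: 14 1-(4,6-dihydroxy-2-methoxy-3-methylphenyl)butan-1-one
Conditions: H2 (1 atm), Pd/C (10 wt %), EtOAc, rt
Reagents that add atoms: none
Why: Hydrogenolysis of the benzylic C–O bond should free O4 under neutral conditions; the O2 methyl ether, which a chelating Lewis acid would remove first, is untouched, and the electron-rich, hydrogen-bonded aryl ketone is not expected to be reduced at 1 atm.

Step 7
Reactants: 6 2-bromo-5-methoxy-3-[(4-methoxyphenyl)methoxy]-4-methylphenol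
Product: 17 5-methoxy-3-[(4-methoxyphenyl)methoxy]-4-methyl-2-(trimethylsilyl)phenyl trifluoromethanesulfonate, via silyl ether 15 (not isolated), via lithium phenoxide 16 (not isolated)
Conditions: HMDS, THF, 65 °C, then evaporation; n-BuLi (1.1 equiv), THF, −100 °C; Tf2O (1.2 equiv), −100 → −78 °C
Reagents that add atoms: hexamethyldisilazane, C[Si](C)(C)N[Si](C)(C)C; trifluoromethanesulfonic anhydride, O=S(=O)(OS(=O)(=O)C(F)(F)F)C(F)(F)F; n-butyllithium, [Li]CCCC (lithium of 16 only)
Why: Same retro-Brook rearrangement sequence as in step 4; here silicon arrives between the phenol oxygen and the 4-methoxybenzyl ether, which is what places that ether ortho to the ketone after step 8.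

Step 8
Reactants: 17 5-methoxy-3-[(4-methoxyphenyl)methoxy]-4-methyl-2-(trimethylsilyl)phenyl trifluoromethanesulfonate; 10 butanoic acid (1.2 equiv)
Product: 20 1-{6-hydroxy-4-methoxy-2-[(4-methoxyphenyl)methoxy]-3-methylphenyl}butan-1-one, via aryne 18 (not isolated), via aryl anion 19 (not isolated)
Conditions: CsF (4 equiv), THF, 125 °C, sealed pressure tube; then aq. NH4Cl
Reagents that add atoms: cesium fluoride, [Cs+].[F-] (cesium of 19 only)
Why: Same formal aryne insertion into the acyl–oxygen bond as in step 5: in aryne 18 the oxygen next to C1 is the 4-methoxybenzyloxy group, which polarises the triple bond in the same sense as methoxy, so butanoate oxygen should add at C6 and the acyl group should migrate to C1 via 19. The ketone thus lies between the benzylic ether on O2 and the new hydroxyl, with the methyl ether on O4.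

Step 9
Reactants: 20 1-{6-hydroxy-4-methoxy-2-[(4-methoxyphenyl)methoxy]-3-methylphenyl}butan-1-one
Product: 21 1-(2,6-dihydroxy-4-methoxy-3-methylphenyl)butan-1-one
Conditions: H2 (1 atm), Pd/C (10 wt %), EtOAc, rt
Reagents that add atoms: none
Why: Hydrogenolysis as in step 6 frees O2 and should give the ring A monomer without any Lewis acid; the O4 methyl ether is inert.

Step 10
Reactants: 21 1-(2,6-dihydroxy-4-methoxy-3-methylphenyl)butan-1-one; 22 1-(2,4,6-trihydroxyphenyl)ethan-1-one (3 equiv)
Product: 25 1-{3-[(3-acetyl-2,4,6-trihydroxyphenyl)methyl]-2,6-dihydroxy-4-methoxy-5-methylphenyl}butan-1-one, via Mannich base 23 (not isolated), via quinone methide 24 (not isolated)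
Conditions: 21, [Me2N=CH2]I (1.0 equiv), Et3N (1.0 equiv), MeCN, 0 °C → rt; then 22, 70 °C, N2
Reagents that add atoms: N,N-dimethylmethyleneiminium iodide, C[N+](C)=C.[I-]
Why: Mannich aminomethylation at C5, the only unsubstituted ring carbon of 21, gives 23; on warming, 23 should lose dimethylamine to the ortho-quinone methide 24, which the phloroglucinol 22 traps through carbon by conjugate addition and rearomatisation. The threefold excess of 22 keeps double alkylation of ring B low, and the surplus is removed by aqueous washing and chromatography.

Step 11
Reactants: 14 1-(4,6-dihydroxy-2-methoxy-3-methylphenyl)butan-1-one; 25 1-{3-[(3-acetyl-2,4,6-trihydroxyphenyl)methyl]-2,6-dihydroxy-4-methoxy-5-methylphenyl}butan-1-one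
Product: 28 1-[3-({3-acetyl-5-[(3-butanoyl-2,6-dihydroxy-4-methoxy-5-methylphenyl)methyl]-2,4,6-trihydroxyphenyl}methyl)-2,6-dihydroxy-4-methoxy-5-methylphenyl]butan-1-one, via Mannich base 26 (not isolated), via quinone methide 27 (not isolated)
Conditions: 14, [Me2N=CH2]I (1.0 equiv), Et3N (1.0 equiv), MeCN, 0 °C → rt; then 25 (1.0 equiv), 60 °C, N2
Reagents that add atoms: N,N-dimethylmethyleneiminium iodide, C[N+](C)=C.[I-]
Why: Mannich aminomethylation followed by quinone methide conjugate addition, as in step 10: C5 of 14 lies between two hydroxyl groups and should be aminomethylated readily, the Mannich base 26 should ionise to quinone methide 27 under milder heating than 23, and the only free nucleophilic carbon left in 25 is B5. Adding 25 only after the iminium salt is consumed prevents aminomethylation of ring B, and the mild final conditions limit redistribution of the bridge already present.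

## Compound list

1 | 3-methoxy-2-methylphenol | COc1cccc(O)c1C | starting material
2 | 1-methoxy-3-[(4-methoxyphenyl)methoxy]-2-methylbenzene | COc1ccc(COc2cccc(OC)c2C)cc1 | intermediate
3 | 2-{3-methoxy-5-[(4-methoxyphenyl)methoxy]-4-methylphenyl}-4,4,5,5-tetramethyl-1,3,2-dioxaborolane | COc1ccc(COc2cc(B3OC(C)(C)C(C)(C)O3)cc(OC)c2C)cc1 | intermediate (not isolated)
4 | 3-methoxy-5-[(4-methoxyphenyl)methoxy]-4-methylphenol | COc1ccc(COc2cc(O)cc(OC)c2C)cc1 | intermediate
5 | 2-bromo-3-methoxy-5-[(4-methoxyphenyl)methoxy]-4-methylphenol | COc1ccc(COc2cc(O)c(Br)c(OC)c2C)cc1 | intermediate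
6 | 2-bromo-5-methoxy-3-[(4-methoxyphenyl)methoxy]-4-methylphenol | COc1ccc(COc2c(Br)c(O)cc(OC)c2C)cc1 | intermediate
7 | {2-bromo-3-methoxy-5-[(4-methoxyphenyl)methoxy]-4-methylphenoxy}trimethylsilane | COc1ccc(COc2cc(O[Si](C)(C)C)c(Br)c(OC)c2C)cc1 | intermediate (not isolated)
8 | lithium 3-methoxy-5-[(4-methoxyphenyl)methoxy]-4-methyl-2-(trimethylsilyl)phenoxide | [Li+].COc1ccc(COc2cc([O-])c([Si](C)(C)C)c(OC)c2C)cc1 | intermediate (not isolated)
9 | 3-methoxy-5-[(4-methoxyphenyl)methoxy]-4-methyl-2-(trimethylsilyl)phenyl trifluoromethanesulfonate | COc1ccc(COc2cc(OS(=O)(=O)C(F)(F)F)c([Si](C)(C)C)c(OC)c2C)cc1 | intermediate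
10 | butanoic acid | CCCC(=O)O | starting material
11 | 3-methoxy-5-[(4-methoxyphenyl)methoxy]-4-methylbenzyne (1,2-didehydrobenzene) | COc1ccc(COC2=CC#CC(OC)=C2C)cc1 | intermediate (not isolated)
12 | cesium 2-(butanoyloxy)-6-methoxy-4-[(4-methoxyphenyl)methoxy]-5-methylbenzen-1-ide | [Cs+].CCCC(=O)Oc1cc(OCc2ccc(OC)cc2)c(C)c(OC)[c-]1 | intermediate (not isolated)
13 | 1-{6-hydroxy-2-methoxy-4-[(4-methoxyphenyl)methoxy]-3-methylphenyl}butan-1-one | CCCC(=O)c1c(OC)c(C)c(OCc2ccc(OC)cc2)cc1O | intermediate
14 | 1-(4,6-dihydroxy-2-methoxy-3-methylphenyl)butan-1-one | CCCC(=O)c1c(OC)c(C)c(O)cc1O | intermediate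
15 | {2-bromo-5-methoxy-3-[(4-methoxyphenyl)methoxy]-4-methylphenoxy}trimethylsilane | COc1ccc(COc2c(Br)c(O[Si](C)(C)C)cc(OC)c2C)cc1 | intermediate (not isolated)
16 | lithium 5-methoxy-3-[(4-methoxyphenyl)methoxy]-4-methyl-2-(trimethylsilyl)phenoxide | [Li+].COc1ccc(COc2c([Si](C)(C)C)c([O-])cc(OC)c2C)cc1 | intermediate (not isolated)
17 | 5-methoxy-3-[(4-methoxyphenyl)methoxy]-4-methyl-2-(trimethylsilyl)phenyl trifluoromethanesulfonate | COc1ccc(COc2c([Si](C)(C)C)c(OS(=O)(=O)C(F)(F)F)cc(OC)c2C)cc1 | intermediate
18 | 5-methoxy-3-[(4-methoxyphenyl)methoxy]-4-methylbenzyne (1,2-didehydrobenzene) | COc1ccc(COC2=C(C)C(OC)=CC#C2)cc1 | intermediate (not isolated)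
19 | cesium 2-(butanoyloxy)-4-methoxy-6-[(4-methoxyphenyl)methoxy]-5-methylbenzen-1-ide | [Cs+].CCCC(=O)Oc1cc(OC)c(C)c(OCc2ccc(OC)cc2)[c-]1 | intermediate (not isolated)
20 | 1-{6-hydroxy-4-methoxy-2-[(4-methoxyphenyl)methoxy]-3-methylphenyl}butan-1-one | CCCC(=O)c1c(OCc2ccc(OC)cc2)c(C)c(OC)cc1O | intermediate
21 | 1-(2,6-dihydroxy-4-methoxy-3-methylphenyl)butan-1-one | CCCC(=O)c1c(O)c(C)c(OC)cc1O | intermediate
22 | 1-(2,4,6-trihydroxyphenyl)ethan-1-one | CC(=O)c1c(O)cc(O)cc1O | starting material
23 | 1-{3-[(dimethylamino)methyl]-2,6-dihydroxy-4-methoxy-5-methylphenyl}butan-1-one | CCCC(=O)c1c(O)c(C)c(OC)c(CN(C)C)c1O | intermediate (not isolated)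
24 | 2-butanoyl-3-hydroxy-5-methoxy-4-methyl-6-methylidenecyclohexa-2,4-dien-1-one | CCCC(=O)C1=C(O)C(C)=C(OC)C(=C)C1=O | intermediate (not isolated)
25 | 1-{3-[(3-acetyl-2,4,6-trihydroxyphenyl)methyl]-2,6-dihydroxy-4-methoxy-5-methylphenyl}butan-1-one | CCCC(=O)c1c(O)c(C)c(OC)c(Cc2c(O)cc(O)c(C(C)=O)c2O)c1O | intermediate
26 | 1-{3-[(dimethylamino)methyl]-2,4-dihydroxy-6-methoxy-5-methylphenyl}butan-1-one | CCCC(=O)c1c(OC)c(C)c(O)c(CN(C)C)c1O | intermediate (not isolated)
27 | 2-butanoyl-5-hydroxy-3-methoxy-4-methyl-6-methylidenecyclohexa-2,4-dien-1-one | CCCC(=O)C1=C(OC)C(C)=C(O)C(=C)C1=O | intermediate (not isolated)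
28 | 1-[3-({3-acetyl-5-[(3-butanoyl-2,6-dihydroxy-4-methoxy-5-methylphenyl)methyl]-2,4,6-trihydroxyphenyl}methyl)-2,6-dihydroxy-4-methoxy-5-methylphenyl]butan-1-one | CCCC(=O)c1c(O)c(C)c(OC)c(Cc2c(O)c(Cc3c(O)c(C)c(OC)c(C(=O)CCC)c3O)c(O)c(C(C)=O)c2O)c1O | target

## Step count and least certain steps

Total: 11 steps. Longest linear sequence: 8 steps (1, 2, 3, 7, 8, 9, 10, 11); the ring C branch (steps 4–6) joins at step 11.

Step 5 (key step). The aryl anion 12 may be protonated before the acyl group shifts, which would stop the sequence at the stage of the aryl ester. The product phenoxide may also be arylated by aryne that is still being generated. The fallback makes the same C1–acyl bond without an aryne. It sets out from 5: n-BuLi (2.2 equiv) in THF at −78 °C should deprotonate the phenol and exchange bromine for lithium, giving lithium 2-lithio-3-methoxy-5-[(4-methoxyphenyl)methoxy]-4-methylphenoxide F1 . F1 is acylated with N-methoxy-N-methylbutanamide, and acidic work-up releases the ketone. This rejoins the route at 13.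

Step 8. The same processes can intervene. In addition, the anion 19 sits next to the benzylic ether and could be quenched by proton transfer from its CH2 group. The fallback sets out from 6 and proceeds in the same way through lithium 2-lithio-5-methoxy-3-[(4-methoxyphenyl)methoxy]-4-methylphenoxide F2 and N-methoxy-N-methylbutanamide. It rejoins at 20.

Step 3. The regioisomers may form in an unfavourable ratio (little 6), may not separate, or may be brominated twice. If they only fail to separate, the mixture can be taken through the conditions of steps 4–6 and divided at the stage of 14 and 21, which differ strongly in polarity and acidity. If 6 is scarce, the ring A monomer is made from the ring C monomer. This fallback sets out from 14: methylation of the free, unchelated O4 hydroxyl (MeI, 1.0 equiv, K2CO3, acetone, rt) should give 1-(6-hydroxy-2,4-dimethoxy-3-methylphenyl)butan-1-one F3 . Chelation-controlled cleavage of the O2 methyl ether of F3 with BCl3 (CH2Cl2, −78 → 0 °C) then rejoins the route at 21.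

Step 2. Borylation may spill over to the 4-methoxybenzyl ring or be slow on the electron-rich arene, and the oxidant may attack the benzylic ether. The fallback borylates before the ether is made. It sets out from 1: pinacolborane masks the hydroxyl, and [Ir(OMe)(cod)]2/dtbpy with B2pin2 should give 2-[3-methoxy-2-methyl-5-(4,4,5,5-tetramethyl-1,3,2-dioxaborolan-2-yl)phenoxy]-4,4,5,5-tetramethyl-1,3,2-dioxaborolane F4 . Aqueous work-up of F4 should give 3-methoxy-2-methyl-5-(4,4,5,5-tetramethyl-1,3,2-dioxaborolan-2-yl)phenol F5 , which is alkylated with 4-methoxybenzyl chloride and K2CO3. This rejoins the route at 3, now isolated, and 3 is oxidised to 4 as in step 2.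

Step 10. Ring B may be alkylated twice, or the quinone methide may form slowly because the C6 hydroxyl of 23 is chelated by the ketone, leaving time for self-condensation. The fallback is the classical alkaline condensation: 21 and an excess of 22 are treated with one equivalent of aqueous formaldehyde in dilute NaOH at room temperature, and 25 is separated from the homodimers. It sets out from 21 and 22 and rejoins at 25. This path makes no new compound and is entered as F0 .

Step 11. The bridge of 25 may redistribute by loss and recapture of quinone methide 24, which would give symmetrical trimers. The fallback inverts the polarity of the last coupling. It sets out from 25: aminomethylation at B5 with the same iminium salt should give 1-[3-({3-acetyl-5-[(dimethylamino)methyl]-2,4,6-trihydroxyphenyl}methyl)-2,6-dihydroxy-4-methoxy-5-methylphenyl]butan-1-one F6 . The ring B quinone methide from F6 is then captured by the highly nucleophilic C5 of 14. This rejoins the route at 28.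

## Further compounds

F1 | step 5 | lithium 2-lithio-3-methoxy-5-[(4-methoxyphenyl)methoxy]-4-methylphenoxide | [Li+].[Li+].COc1ccc(COc2cc([O-])[c-]c(OC)c2C)cc1
F2 | step 8 | lithium 2-lithio-5-methoxy-3-[(4-methoxyphenyl)methoxy]-4-methylphenoxide | [Li+].[Li+].COc1ccc(COc2[c-]c([O-])cc(OC)c2C)cc1
F3 | step 3 | 1-(6-hydroxy-2,4-dimethoxy-3-methylphenyl)butan-1-one | CCCC(=O)c1c(OC)c(C)c(OC)cc1O
F4 | step 2 | 2-[3-methoxy-2-methyl-5-(4,4,5,5-tetramethyl-1,3,2-dioxaborolan-2-yl)phenoxy]-4,4,5,5-tetramethyl-1,3,2-dioxaborolane | COc1cc(B2OC(C)(C)C(C)(C)O2)cc(OB2OC(C)(C)C(C)(C)O2)c1C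
F5 | step 2 | 3-methoxy-2-methyl-5-(4,4,5,5-tetramethyl-1,3,2-dioxaborolan-2-yl)phenol | COc1cc(B2OC(C)(C)C(C)(C)O2)cc(O)c1C
F0 | step 10 | none | none
F6 | step 11 | 1-[3-({3-acetyl-5-[(dimethylamino)methyl]-2,4,6-trihydroxyphenyl}methyl)-2,6-dihydroxy-4-methoxy-5-methylphenyl]butan-1-one | CCCC(=O)c1c(O)c(C)c(OC)c(Cc2c(O)c(CN(C)C)c(O)c(C(C)=O)c2O)c1O
A1 | alternative 1 | 2,2'-{[2,4,6-tris(benzyloxy)-1,3-phenylene]bis(methylene)}bis(3-ethoxycyclobut-2-en-1-one) | c1c(OCc2ccccc2)c(CC2=C(OCC)CC2=O)c(OCc2ccccc2)c(CC2=C(OCC)CC2=O)c1OCc1ccccc1
A2 | alternative 1 | 1-methoxyprop-1-yne | CC#COC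
A3 | alternative 1 | 4,4'-{[2,4,6-tris(benzyloxy)-1,3-phenylene]bis(methylene)}bis(5-ethoxy-3-methoxy-2-methylphenol) | c1c(OCc2ccccc2)c(Cc2c(OCC)cc(O)c(C)c2OC)c(OCc2ccccc2)c(Cc2c(OCC)cc(O)c(C)c2OC)c1OCc1ccccc1
A4 | alternative 2 | 1-[2,6-bis(benzyloxy)-4-iodophenyl]ethan-1-one | CC(=O)c1c(OCc2ccccc2)cc(I)cc1OCc1ccccc1
A5 | alternative 2 | 1-[2,6-bis(benzyloxy)-3-(chloromethyl)-4-methoxy-5-methylphenyl]butan-1-one | CCCC(=O)c1c(OCc2ccccc2)c(C)c(OC)c(CCl)c1OCc1ccccc1
A6 | alternative 2 | bicyclo[2.2.1]hept-2-ene (norbornene) | C1=CC2CCC1C2
A7 | alternative 2 | bis(pinacolato)diboron | CC1(C)OB(OC1(C)C)B1OC(C)(C)C(C)(C)O1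
A8 | alternative 2 | 1,1'-{[5-acetyl-4,6-bis(benzyloxy)-2-(4,4,5,5-tetramethyl-1,3,2-dioxaborolan-2-yl)-1,3-phenylene]bis[methylene(2,6-bis(benzyloxy)-4-methoxy-5-methyl-3,1-phenylene)]}bis(butan-1-one) | CC(=O)c1c(OCc2ccccc2)c(Cc2c(OC)c(C)c(OCc3ccccc3)c(C(=O)CCC)c2OCc2ccccc2)c(B2OC(C)(C)C(C)(C)O2)c(Cc2c(OC)c(C)c(OCc3ccccc3)c(C(=O)CCC)c2OCc2ccccc2)c1OCc1ccccc1
A9 | alternative 3 | 5-butanoyl-2,2-dimethyl-1,3-dioxane-4,6-dione | CCCC(=O)C1C(=O)OC(C)(C)OC1=O
A10 | alternative 3 | 3-oxohex-1-en-1-one (butyrylketene) | CCCC(=O)C=C=O
A11 | alternative 3 | 1,3,5-tris(benzyloxy)-2,4-bis{3,5-dimethoxy-4-methyl-5-[(trimethylsilyl)oxy]penta-2,4-dien-1-yl}benzene (alkene geometry not defined) | c1c(OCc2ccccc2)c(CC=C(OC)C(C)=C(OC)O[Si](C)(C)C)c(OCc2ccccc2)c(CC=C(OC)C(C)=C(OC)O[Si](C)(C)C)c1OCc1ccccc1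
A12 | alternative 3 | 1,1'-{[2,4,6-tris(benzyloxy)-1,3-phenylene]bis[methylene(2,6-dihydroxy-4-methoxy-5-methyl-3,1-phenylene)]}bis(butan-1-one) | c1c(OCc2ccccc2)c(Cc2c(O)c(C(=O)CCC)c(O)c(C)c2OC)c(OCc2ccccc2)c(Cc2c(O)c(C(=O)CCC)c(O)c(C)c2OC)c1OCc1ccccc1
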